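**Retrosynthetic overview**
1. Feature: ring B (C1'–C6') is a 6'-pentylbenzene with oxygen on C1', C2' and C4'. The C1' oxygen is the ether bridge to C8 of the isocoumarin (benzo ring A fused to pyranone ring C). Without it ring B is the 5-pentylresorcinol (olivetol) nucleus, so the enone-plus-malonate construction of that nucleus applies if the malonate carbon that becomes C1' already carries O-8.
2. Key disconnection: C1'–C6' and C2'–C3' of ring B, leading back to the 8-O-malonyl isocoumarin and (E)-non-3-en-2-one (Michael–Claisen, 3+3). The crowded diaryl ether is thereby reduced to an O-alkylation at an sp3 carbon.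
3. Endgame: removal of the C1' ester, methyl enol ether at C4', dehydrogenation of ring B (C2' emerges as the free OH), debenzylation of O-6.
4. Isocoumarin: C4–C3 bond by benzylic lithiation of orsellinate dimethyl ether and acylation with the hexanoic Weinreb amide. Then O2–C1 lactonisation with demethylation, O-6 benzylation and O-8 alkylation with bromomalonate.
5. Order of rings: ring A is bought with methyl orsellinate, ring C closes in step 4, ring B closes in step 7 and becomes aromatic in step 10.

Key step: step 7

Remark on the chemistry: locants C1–C8a refer to the isocoumarin and C1'–C6' to ring B (C1' bears the ether oxygen). The target has no stereocentre, so the cyclohexane-stage intermediates of ring B are carried as racemic diastereomer mixtures and are drawn in one tautomeric form.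

Step 1
Reactants: 1 methyl orsellinate (methyl 2,4-dihydroxy-6-methylbenzoate)
Product: 2 methyl 2,4-dimethoxy-6-methylbenzoate
Conditions: MeI (3 equiv), K2CO3 (3 equiv), acetone, reflux
Reagents that add atoms: iodomethane, CI
Why: Williamson ether synthesis: with excess MeI at reflux the hydrogen-bonded 2-OH should be alkylated as well as the free 4-OH, which removes both acidic protons before the lithiation of step 3.

Step 2
Reactants: 3 hexanoyl chloride
Product: 4 N-methoxy-N-methylhexanamide (Weinreb amide)
Conditions: MeNH(OMe)·HCl (1.1 equiv), Et3N (2.2 equiv), CH2Cl2, 0 °C to rt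
Reagents that add atoms: N,O-dimethylhydroxylamine hydrochloride, CNOC.Cl
Why: Weinreb amide formation by N-acylation of N,O-dimethylhydroxylamine with the acid chloride, Et3N taking up both equivalents of HCl.

Step 3
Reactants: 2 methyl 2,4-dimethoxy-6-methylbenzoate, 4 N-methoxy-N-methylhexanamide
Product: 5 methyl 2,4-dimethoxy-6-(2-oxoheptyl)benzoate
Conditions: LiN(i-Pr)2 (1.05 equiv), THF, −78 °C; then 4 (1.2 equiv), −78 to −30 °C; 1 M HCl
Reagents that add atoms: none
Why: Lateral (benzylic) lithiation of an o-toluate followed by Weinreb ketone synthesis: the ester-stabilised benzylic anion adds once to 4 and the chelated tetrahedral adduct survives until the quench, which should rule out over-addition and proton transfer from the more acidic ketone product.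

Step 4
Reactants: 5 methyl 2,4-dimethoxy-6-(2-oxoheptyl)benzoate
Product: 7 dihydroxyisocoumarin 6,8-dihydroxy-3-pentyl-1H-isochromen-1-one, via 8-hydroxy-6-methoxy-3-pentylisocoumarin 6 (not isolated)
Conditions: BBr3 (5 equiv), CH2Cl2, −78 °C to rt; then H2O
Reagents that add atoms: none
Why: BBr3 aryl methyl ether cleavage coupled with acid-promoted enol lactonisation: the methoxy group chelated to the ester falls first, the boron-activated ester carbon is captured 6-exo-trig by the enol oxygen of the benzylic ketone to close ring C (6), and the excess reagent then cleaves the O-6 methyl ether, the enol lactone being inert to BBr3.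

Step 5
Reactants: 7 6,8-dihydroxy-3-pentyl-1H-isochromen-1-one
Product: 8 monobenzyl ether 6-(benzyloxy)-8-hydroxy-3-pentyl-1H-isochromen-1-one
Conditions: BnBr (1.05 equiv), K2CO3 (1.2 equiv), acetone, reflux
Reagents that add atoms: benzyl bromide, BrCc1ccccc1
Why: Regioselective Williamson etherification: the O-8 proton is held in a hydrogen bond to the lactone carbonyl and its oxygen is flanked by C1, so that one equivalent of BnBr with a mild base should react only at the more acidic and unhindered 6-OH.

Step 6
Reactants: 8 6-(benzyloxy)-8-hydroxy-3-pentyl-1H-isochromen-1-one, 9 dimethyl 2-bromomalonate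
Product: 10 dimethyl 2-{[6-(benzyloxy)-1-oxo-3-pentyl-1H-isochromen-8-yl]oxy}malonate
Conditions: Cs2CO3 (1.3 equiv), DMF, 0 °C; slow addition of 9 (1.3 equiv); 0 °C to rt
Reagents that add atoms: none
Why: Williamson-type SN2 O-alkylation of a phenoxide with a 2-halomalonate, the usual access to aryloxymalonates: Cs2CO3 in DMF frees the chelated O-8 as a reactive phenoxide, bromide leaves from a carbon activated by two esters, and slow addition of 9 at low temperature should hold back self-condensation of 9, bromine transfer and further reaction of the acidic product.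

Step 7
Reactants: 10 dimethyl 2-{[6-(benzyloxy)-1-oxo-3-pentyl-1H-isochromen-8-yl]oxy}malonate, 11 (E)-non-3-en-2-one
Product: 13 methyl 1-{[6-(benzyloxy)-1-oxo-3-pentyl-1H-isochromen-8-yl]oxy}-2,4-dioxo-6-pentylcyclohexane-1-carboxylate (racemic C1'/C6' diastereomer mixture), via Michael adduct 12 (not isolated)
Conditions: KOt-Bu (1.05 equiv), THF/t-BuOH (4:1), 0 °C; then 11 (1.2 equiv), 0 to 45 °C; cold 1 M HCl
Reagents that add atoms: none
Why: KOt-Bu deprotonates the malonate C–H of 10 completely, the soft doubly stabilised carbanion adds 1,4 to C4 of 11 and forms C1'–C6' (adduct 12), t-BuOH relays protons from the first-formed internal enolate to the methyl-ketone enolate, and this attacks one of the two ester groups with loss of methoxide and forms C2'–C3'. The closest known reaction type is the Michael–Claisen (3+3) annulation of malonic esters with alkenyl methyl ketones that delivers 5-alkylcyclohexane-1,3-diones, applied here to a 2-aryloxy-substituted malonate. Ring B closes in a 6-(enolexo)-exo-trig Claisen (Dieckmann-type) mode, and because the internal enolate could only form a four-membered ring, the ester carbon must become C2' and the ketone carbon C4'. C1' and C6' are formed without control, as a racemic mixture of diastereomers that depends on which diastereotopic ester is attacked, and this is accepted because both centres become sp2 in step 10. The crowded and reversible Michael addition is drawn forward because the released methoxide is protonated at once by the much more acidic 1,3-dione, whose delocalised enolate is the thermodynamic sink and is too weak a base or nucleophile to react further. The needed chemoselectivity is survival of the enol lactone of ring C: with one equivalent of base no free alkoxide persists, t-BuO– is too bulky for acyl attack, and the C1 carbonyl is held coplanar with ring A, so that the carbanion tethered through O-8 could reach its pi face only through a strained peri-fused five-membered transition state.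

Step 8
Reactants: 13 methyl 1-{[6-(benzyloxy)-1-oxo-3-pentyl-1H-isochromen-8-yl]oxy}-2,4-dioxo-6-pentylcyclohexane-1-carboxylate
Product: 14 dione 6-(benzyloxy)-8-[(2,4-dioxo-6-pentylcyclohexyl)oxy]-3-pentyl-1H-isochromen-1-one (racemic diastereomer mixture)
Conditions: LiCl (4 equiv), H2O (3 equiv), DMSO, 140 °C
Reagents that add atoms: none
Why: Krapcho demethoxycarbonylation of a fully substituted beta-keto ester: chloride removes the ester methyl group by SN2, the carboxylate loses CO2 with the C2' carbonyl as electron sink, and the enolate is protonated at once by water or by the acidic dione, all in a near-neutral medium that should spare lactone, benzyl ether and aryloxy group, while C1' becomes a CH centre of no lasting stereochemical consequence.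

Step 9
Reactants: 14 6-(benzyloxy)-8-[(2,4-dioxo-6-pentylcyclohexyl)oxy]-3-pentyl-1H-isochromen-1-one
Product: 15 enol ether 6-(benzyloxy)-8-[(4-methoxy-2-oxo-6-pentylcyclohex-3-en-1-yl)oxy]-3-pentyl-1H-isochromen-1-one (racemic diastereomer mixture)
Conditions: HC(OMe)3 (2 equiv), p-TsOH·H2O (5 mol %), MeOH, rt
Reagents that add atoms: trimethyl orthoformate, COC(OC)OC
Why: Acid-catalysed enol etherification of a cyclic 1,3-dione (vinylogous esterification) is reversible, so the two possible vinylogous esters equilibrate and the methoxy group should settle on C4', which lies between two CH2 groups in the dione, rather than on C2', where it would clash with the bulky C1' aryloxy group, in line with the usual behaviour of 4-substituted cyclohexane-1,3-diones, and any minor regioisomer is removed by chromatography and re-equilibrated.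

Step 10
Reactants: 15 6-(benzyloxy)-8-[(4-methoxy-2-oxo-6-pentylcyclohex-3-en-1-yl)oxy]-3-pentyl-1H-isochromen-1-one
Product: 16 phenol 6-(benzyloxy)-8-(2-hydroxy-4-methoxy-6-pentylphenoxy)-3-pentyl-1H-isochromen-1-one
Conditions: DDQ (1.2 equiv), 1,4-dioxane, 90 °C
Reagents that add atoms: none
Why: DDQ dehydrogenation of a cyclohexenone to a phenol: the dienol of the vinylogous ester gives up the C6' hydrogen as hydride to the quinone and the resulting dienone tautomerises to the arene, which erases both sp3 centres and leaves C2'–OH free and C4'–OMe in place, while the non-basic medium keeps any C1' enolate away from the lactone and the benzyl ether on the electron-poor isocoumarin oxygen should resist the oxidant.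

Step 11
Reactants: 16 6-(benzyloxy)-8-(2-hydroxy-4-methoxy-6-pentylphenoxy)-3-pentyl-1H-isochromen-1-one
Product: 17 target 6-hydroxy-8-(2-hydroxy-4-methoxy-6-pentylphenoxy)-3-pentyl-1H-isochromen-1-one
Conditions: BCl3 (3 equiv), C6HMe5 (5 equiv), CH2Cl2, −78 °C; then H2O
Reagents that add atoms: none
Why: Lewis-acid debenzylation with BCl3 and pentamethylbenzene as a non-basic benzyl cation scavenger cleaves the aryl benzyl ether at −78 °C, where the unchelated C4' methyl ether, the diaryl ether and the enol lactone are inert, and it avoids hydrogenation conditions that could saturate C3=C4.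

**Compound list**
1 | methyl orsellinate (methyl 2,4-dihydroxy-6-methylbenzoate) | COC(=O)c1c(C)cc(O)cc1O | starting material
2 | methyl 2,4-dimethoxy-6-methylbenzoate | COC(=O)c1c(C)cc(OC)cc1OC | intermediate
3 | hexanoyl chloride | CCCCCC(=O)Cl | starting material
4 | N-methoxy-N-methylhexanamide | CCCCCC(=O)N(C)OC | intermediate
5 | methyl 2,4-dimethoxy-6-(2-oxoheptyl)benzoate | CCCCCC(=O)Cc1cc(OC)cc(OC)c1C(=O)OC | intermediate
6 | 8-hydroxy-6-methoxy-3-pentyl-1H-isochromen-1-one (not isolated) | CCCCCc1cc2cc(OC)cc(O)c2c(=O)o1 | intermediate
7 | 6,8-dihydroxy-3-pentyl-1H-isochromen-1-one | CCCCCc1cc2cc(O)cc(O)c2c(=O)o1 | intermediate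
8 | 6-(benzyloxy)-8-hydroxy-3-pentyl-1H-isochromen-1-one | CCCCCc1cc2cc(OCc3ccccc3)cc(O)c2c(=O)o1 | intermediate
9 | dimethyl 2-bromomalonate | COC(=O)C(Br)C(=O)OC | starting material
10 | dimethyl 2-{[6-(benzyloxy)-1-oxo-3-pentyl-1H-isochromen-8-yl]oxy}malonate | CCCCCc1cc2cc(OCc3ccccc3)cc(OC(C(=O)OC)C(=O)OC)c2c(=O)o1 | intermediate
11 | (E)-non-3-en-2-one | CCCCC/C=C/C(C)=O | starting material
12 | dimethyl 2-{[6-(benzyloxy)-1-oxo-3-pentyl-1H-isochromen-8-yl]oxy}-2-(2-oxononan-4-yl)malonate (racemic, not isolated) | CCCCCC(CC(C)=O)C(Oc1cc(OCc2ccccc2)cc2cc(CCCCC)oc(=O)c12)(C(=O)OC)C(=O)OC | intermediate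
13 | methyl 1-{[6-(benzyloxy)-1-oxo-3-pentyl-1H-isochromen-8-yl]oxy}-2,4-dioxo-6-pentylcyclohexane-1-carboxylate (racemic diastereomer mixture) | CCCCCC1CC(=O)CC(=O)C1(Oc1cc(OCc2ccccc2)cc2cc(CCCCC)oc(=O)c12)C(=O)OC | intermediate
14 | 6-(benzyloxy)-8-[(2,4-dioxo-6-pentylcyclohexyl)oxy]-3-pentyl-1H-isochromen-1-one (racemic diastereomer mixture) | CCCCCC1CC(=O)CC(=O)C1Oc1cc(OCc2ccccc2)cc2cc(CCCCC)oc(=O)c12 | intermediate
15 | 6-(benzyloxy)-8-[(4-methoxy-2-oxo-6-pentylcyclohex-3-en-1-yl)oxy]-3-pentyl-1H-isochromen-1-one (racemic diastereomer mixture) | CCCCCC1CC(OC)=CC(=O)C1Oc1cc(OCc2ccccc2)cc2cc(CCCCC)oc(=O)c12 | intermediate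
16 | 6-(benzyloxy)-8-(2-hydroxy-4-methoxy-6-pentylphenoxy)-3-pentyl-1H-isochromen-1-one | CCCCCc1cc2cc(OCc3ccccc3)cc(Oc3c(O)cc(OC)cc3CCCCC)c2c(=O)o1 | intermediate
17 | 6-hydroxy-8-(2-hydroxy-4-methoxy-6-pentylphenoxy)-3-pentyl-1H-isochromen-1-one (CNP0409817.0, no stereocentre) | CCCCCc1cc2cc(O)cc(Oc3c(O)cc(OC)cc3CCCCC)c2c(=O)o1 | target

Total step count: 11. Longest linear sequence: 10 (steps 1 and 3 to 11, from 1).

**Steps most likely to fail**

Step 7. The addition of a fully substituted carbanion to a beta-alkylated enone may stay on the side of the reactants (retro-Michael). The long exposure to base may then open the enol lactone or let the tethered carbanion attack C1. The fallback sets out from 8 and forms the C1'–O bond by substitution instead of building ring B around it.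
- Commercial 5-pentylcyclohexane-1,3-dione F1 is symmetrical and can give only one enol ether. HC(OMe)3 and catalytic p-TsOH in MeOH convert it into 3-methoxy-5-pentylcyclohex-2-en-1-one F2.
- Kinetic alpha'-deprotonation with LiN(i-Pr)2 at −78 °C (Stork–Danheiser regiochemistry) and a quench with N-bromosuccinimide should give 6-bromo-3-methoxy-5-pentylcyclohex-2-en-1-one F3.
- The phenoxide of 8 (K2CO3, DMF, rt) then displaces the alpha-keto bromide in a Williamson-type SN2 reaction.
- The route is rejoined at 15, with the position of the methoxy group fixed by construction.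

Step 9. Etherification may be unselective, because the C1' aryloxy group also raises the electrophilicity of the neighbouring C2' carbonyl. Methanol may then attack there and the methyl group may end on the wrong oxygen. The fallback sets out from 14, aromatises first and differentiates the two oxygens only as phenols.
- Soft enolisation with TMSOTf and Et3N (CH2Cl2, 0 °C) gives the 2',4'-bis(trimethylsilyloxy)cyclohexa-1,3-diene F4.
- DDQ in toluene at rt dehydrogenates this cyclohexadiene to the bis(trimethylsilyl) ether of the resorcinol F5.
- Dilute HCl in THF frees 6-(benzyloxy)-8-(2,4-dihydroxy-6-pentylphenoxy)-3-pentyl-1H-isochromen-1-one F6.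
- One equivalent of MeI with K2CO3 in acetone should then methylate the C4'–OH, which lies between two CH positions, in preference to the C2'–OH next to the twisted aryloxy group.
- The route is rejoined at 16.

Step 10. The temperature needed for enolisation may allow over-oxidation of the electron-rich phenol as it forms, or hydride abstraction from the benzylic O–CH2 group with loss of the protecting group. The fallback sets out from 15 and separates enolisation from oxidation.
- TMSOTf and Et3N (CH2Cl2, 0 °C) give the 4'-methoxy-2'-(trimethylsilyloxy)cyclohexa-1,3-diene F7.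
- Pd(OAc)2 in MeCN at rt (Saegusa–Ito oxidation) should convert it, through an oxa-allyl palladium species and beta-hydride elimination of the C6' hydrogen, into the dienone.
- The dienone tautomerises to the phenol, and the route is rejoined at 16.

**Further compounds**
F1 | step 7 | 5-pentylcyclohexane-1,3-dione (bought) | CCCCCC1CC(=O)CC(=O)C1
F2 | step 7 | 3-methoxy-5-pentylcyclohex-2-en-1-one (racemic) | CCCCCC1CC(=O)C=C(OC)C1
F3 | step 7 | 6-bromo-3-methoxy-5-pentylcyclohex-2-en-1-one (racemic diastereomer mixture) | CCCCCC1CC(OC)=CC(=O)C1Br
F4 | step 9 | 6-(benzyloxy)-3-pentyl-8-{[6-pentyl-2,4-bis(trimethylsilyloxy)cyclohexa-1,3-dien-1-yl]oxy}-1H-isochromen-1-one (racemic) | CCCCCC1CC(O[Si](C)(C)C)=CC(O[Si](C)(C)C)=C1Oc1cc(OCc2ccccc2)cc2cc(CCCCC)oc(=O)c12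
F5 | step 9 | 6-(benzyloxy)-3-pentyl-8-[6-pentyl-2,4-bis(trimethylsilyloxy)phenoxy]-1H-isochromen-1-one | CCCCCc1cc2cc(OCc3ccccc3)cc(Oc3c(O[Si](C)(C)C)cc(O[Si](C)(C)C)cc3CCCCC)c2c(=O)o1
F6 | step 9 | 6-(benzyloxy)-8-(2,4-dihydroxy-6-pentylphenoxy)-3-pentyl-1H-isochromen-1-one | CCCCCc1cc2cc(OCc3ccccc3)cc(Oc3c(O)cc(O)cc3CCCCC)c2c(=O)o1
F7 | step 10 | 6-(benzyloxy)-8-{[4-methoxy-6-pentyl-2-(trimethylsilyloxy)cyclohexa-1,3-dien-1-yl]oxy}-3-pentyl-1H-isochromen-1-one (racemic) | CCCCCC1CC(OC)=CC(O[Si](C)(C)C)=C1Oc1cc(OCc2ccccc2)cc2cc(CCCCC)oc(=O)c12
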